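**Assumption:** (2R,3R)-fustin, an isolated heartwood flavonoid stocked by phytochemical suppliers, is accepted as a purchased starting material alongside bulk (+)-catechin; its ee is confirmed by chiral HPLC before use.

## Retrosynthetic overview

1. All four rings and four of the five stereocentres are bought. (2R,3R)-Fustin (1) carries the upper C-ring with C2 and C3 set and is reduced to the flavan-3,4-diol 2; (+)-catechin (3) is the complete lower unit.
2. The only strategic disconnection in target 4 is the interflavanyl C4(upper)–C8(lower) bond, giving the A-ring p-quinone methide of 2 (electrophile) and C8 of 3 (nucleophile).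
3. The quinone methide is generated by light from unprotected 2 under neutral conditions and captured in situ. C4 is set by the resident C2/C3 centres (attack anti to the 3-OH gives 4α).
4. No ring is built and no protecting group is used. Order of events: C4=O to C4–OH (step 1), then C4–OH to C4–C8 (step 2).

## Route

**Step 1**
Reactants: 1, (2R,3R)-fustin [(2R,3R)-2-(3,4-dihydroxyphenyl)-3,7-dihydroxychroman-4-one; 2,3-trans]
Product: 2, (+)-mollisacacidin [(2R,3S,4R)-2-(3,4-dihydroxyphenyl)chromane-3,4,7-triol; 2,3-trans-3,4-trans]
Conditions: NaBH4 (3 equiv), EtOH, 0 °C to rt, N2; quench with AcOH to pH 6 at 0 °C (no mineral acid); co-evaporate with MeOH to remove borate; EtOAc extraction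
Reagents that add atoms: none (hydride only)
Why: Borohydride reduction of an α-hydroxy aryl ketone; hydride adds axially to the half-chair with 2-aryl and 3-OH equatorial, giving the equatorial 4-OH (3,4-trans). C2 and C3 are untouched, and the C4 configuration is immaterial because C4 is planarised in step 2.

**Step 2**
Reactants: 2, (+)-mollisacacidin (1 equiv, 10 mM); 3, (+)-catechin [(2R,3S)-2-(3,4-dihydroxyphenyl)chromane-3,5,7-triol] (4 equiv)
Product: 4, fisetinidol-(4α,8)-catechin [upper unit 2R,3S,4S, all-trans; lower unit 2R,3S; bond from upper C4 to lower C8]
Conditions: hν (UV-B, 300 ± 15 nm), Ar-sparged H2O–MeCN 1:1, pH 6–7 (no acid), 5–10 °C, quartz/FEP flow coil, run to about 60% conversion of 2; Sephadex LH-20 (EtOH) then prep. RP-HPLC; recover 2 and 3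
Reagents that add atoms: none beyond reactant 3, (+)-catechin, Oc1cc(O)c2c(c1)O[C@H](c1ccc(O)c(O)c1)[C@@H](O)C2 (water is lost)
Why: Proposed new method: excitation of the 7-hydroxy (resorcinol-type) A-ring of 2 makes the phenol a strong excited-state acid; proton transfer to water and loss of the para-benzylic C4-hydroxide give the neutral A-ring p-quinone methide without acid, and the phloroglucinol-type C8 of 3 adds to C4 anti to the equatorial 3-OH, then tautomerises to the all-equatorial 4α (3,4-trans) product, so C4 is set by substrate control. Water re-addition only regenerates 2 or its C4 epimer, both competent precursors. The closest known reaction types are photodehydration of hydroxybenzyl alcohols to quinone methides with nucleophile capture, and the acid-catalysed flavan-3,4-diol/flavan-3-ol condensation; the photochemical version has not been shown for flavan-3,4-diols or for interflavanyl C–C bond formation.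

Expected behaviour of step 2: the 4β,8 and 4α,6 isomers and some trimer should form alongside 4 and are removed chromatographically. Excess 3 limits over-alkylation of the product at C6. The feed is checked by HPLC for C2 epimers (photochemical O1–C2 opening and reclosure should favour the 2,3-trans forms already present).

## Compound list

1 | (2R,3R)-fustin | Oc1ccc2c(c1)O[C@H](c1ccc(O)c(O)c1)[C@@H](O)C2=O | starting material
2 | (+)-mollisacacidin, (2R,3S,4R)-flavan-3,4-diol | Oc1ccc2c(c1)O[C@H](c1ccc(O)c(O)c1)[C@@H](O)[C@@H]2O | intermediate
3 | (+)-catechin, (2R,3S) | Oc1cc(O)c2c(c1)O[C@H](c1ccc(O)c(O)c1)[C@@H](O)C2 | starting material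
4 | fisetinidol-(4α,8)-catechin | Oc1ccc2c(c1)O[C@H](c1ccc(O)c(O)c1)[C@@H](O)[C@@H]2c1c(O)cc(O)c2c1O[C@H](c1ccc(O)c(O)c1)[C@@H](O)C2 | target

## Summary

Total steps: 2. Longest linear sequence: 2.

Steps most likely to fail (the route has only two steps, so step 2 is entered twice for two independent failure modes):

1. **Step 2, the proposed photochemical quinone-methide generation.** Risks are a low quantum yield (3 absorbs most of the light), photo-epimerisation at C2 of either unit, or photo-oxidation of the catechols. Fallback (known chemistry): ionise 2 thermally instead, by the classical acid-catalysed condensation of 2 with excess 3 in 0.1 M aqueous HCl at rt, which gives 4 directly.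
2. **Step 2, selectivity and isolation.** Risks are 4α/4β and C8/C6 mixtures and trimers that make isolation of pure 4 low-yielding. Fallback: switch to protected partners, a standard approach for related flavan-3-ol dimers. Couple a 7,3',4'-tri-O-benzyl-fisetinidol C4 electrophile (from benzylated 1, then NaBH4) with 5,7,3',4'-tetra-O-benzylcatechin under TMSOTf in CH2Cl2 at −78 °C, which should be 3,4-trans and C8 selective, then hydrogenolyse (H2, Pd(OH)2/C).
3. **Step 1.** Risks are base-induced epimerisation or ring-opening of the free-phenolic dihydroflavonol, borate complexation of the catechol, or self-condensation of 2 on work-up. Fallback: mask the phenols first (TBSCl, imidazole), reduce the now non-ionisable ketone under Luche conditions (NaBH4, CeCl3, MeOH, −40 °C), then desilylate with Et3N·3HF before step 2.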